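## Structural features

Siphulin (21) is a 4H-chromen-4-one (benzo ring A fused to pyranone ring B) with a heptyl chain at C5 and a hydroxyl at C7. Its C2 is joined through one methylene carbon to ring C, a 2,4-dihydroxybenzoic acid whose carboxyl-bearing carbon lies between a hydroxyl-bearing carbon and the methylene-bearing carbon. The target has no stereocentre, so the problem is one of regiochemistry and functional-group tolerance. The β-resorcylic acid of ring C is the fragile group: it is shielded on both sides and loses CO2 in strong acid or on heating once its phenols are free, so neither late hydrolysis of a hindered ester nor harsh ether cleavage is a safe way to reach it. The methylene is doubly activated (benzylic and vinylogously alpha to the C4 carbonyl), and the C2=C3 bond is a reducible Michael acceptor. The real difficulty is to close ring B and deliver the carboxyl in free form, while both aryl rings carry contiguous substituents (on ring A the carbonyl-bearing carbon sits between the heptyl-bearing and an oxygen-bearing carbon). The key step exploits the fact that chromone C2, the methylene and the carboxyl carbon become C3, C4 and C1 of a 6,8-dioxygenated isocoumarin when the carboxyl oxygen is closed onto C2. That enol lactone is the internally protected form of the 1,3-diketone from which the chromone derives, and its C3 lies 1,3 to the ring A ketone, so the ring A phenol can take C3 over from the lactone oxygen.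

## Logic of the disconnections

**21 to 20.** The three aryl O–CH2Ph bonds are cut. The phenols are carried as benzyl ethers so that the last step is a neutral hydrogenolysis; this replaces a Lewis-acid ether cleavage, which would endanger the β-resorcylic acid. The carboxyl is already free in 20. The forward step must remove three benzyl groups without reducing the C2=C3 bond of ring B.

**20 to 17 (through 19 and 18).** The O1–C2 bond of ring B is cut and, in the same retrosynthetic move, the carboxyl oxygen is joined to that carbon, which turns C2, the methylene and the carboxyl carbon into C3, C4 and C1 of an isocoumarin. This stores the acid as an enol lactone, so no ester has to be hydrolysed, and makes ring B closure an isomerisation. The forward step needs an acid that unmasks the ring A phenol, leaves the benzyl ethers in place and offers no external nucleophile to the lactone.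

**17 to 16 to 15.** The ketone is taken back to a carbinol and the carbinol to its silyl ether. A ketone that is beta,gamma to an alkyne could not survive the coupling and the cyclisation (it would isomerise to an allenone or close to a furan), so the carbonyl is carried as a protected alcohol. Fluoride and the oxidant must leave the enol lactone and the acetal untouched.

**15 to 14.** The lactone O2–C3 bond is cut to give an ortho-alkynylbenzoic acid. The heterocycle becomes a linear diaryl alkyne, and no redox change is needed. The forward cyclisation must be 6-endo, not 5-exo, and must run under near-neutral conditions.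

**14 to 13.** The acid is taken back to the aldehyde. The formyl group is what the formylation installs and it activates the neighbouring iodide for coupling; this also avoids hydrolysing a doubly ortho-substituted ester. The oxidation must spare the alkyne and the alkoxy arenes.

**13 to 8 and 12.** The C(sp)–C(aryl) bond is cut. This divides the molecule into a ring A fragment and a ring C fragment of similar size. The coupling needs a terminal alkyne and a halide ortho to the formyl group.

**8 to 7 to 5 and 6.** The O–Si bond is cut, then the bond between the carbinol carbon and the propargylic CH2. Fragment 6 supplies in one piece the three carbons that become C3, C2 and the methylene of 21. The addition must give the homopropargylic, not the allenic, alcohol at a hindered aldehyde.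

**5 to 4 to 3 to 1.** The O–CH2OMe bond, the O–benzyl bond and the aryl–CHO bond are cut in turn. Formylation of symmetric 1 beside the heptyl chain sets the ring A pattern. The hydrogen bond to the formyl group differentiates the two hydroxyls: the para one is benzylated first, and the ortho one then receives the acid-labile acetal that the key step needs.

**12 to 10 to 9.** The aryl–CHO bond and two O–benzyl bonds are cut. Formylation between the iodine and a benzyloxy group sets the contiguous iodine, formyl, oxygen sequence that becomes the methylene-bearing carbon, the carboxyl and a hydroxyl of ring C.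

## Other disconnections considered

**Alternative 1:** Ring C itself is cut at C1'–C6' and C2'–C3' (C1' bears the methylene, C2' the carboxyl), which makes it the sum of a two-carbon alkyne and a four-carbon diene.

- Forward key step: benzyl 4-[7-(benzyloxy)-5-heptyl-4-oxo-4H-chromen-2-yl]but-2-ynoate A1 and 1-methoxy-1,3-bis(trimethylsilyloxy)buta-1,3-diene A2 would undergo a thermal Diels–Alder addition. Loss of the methoxy group and of both silyl groups would aromatise the adduct to benzyl 2-{[7-(benzyloxy)-5-heptyl-4-oxo-4H-chromen-2-yl]methyl}-4,6-dihydroxybenzoate A3.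
- In favour: the regiochemistry is electronically matched, because the nucleophilic CH2 terminus of A2 should bond to the beta carbon of A1 and so place the carboxyl between a hydroxyl and the methylene.
- Better than the chosen plan: no halogenated ring C fragment and no palladium coupling are needed.
- Equal to the chosen plan: ring C arrives with free hydroxyls and a benzyl ester, so one hydrogenolysis of A3 would give 21.
- Against: the methylene of A1 lies between chromone C2 and a conjugated alkyne, so prototropic shift to an allenoate or dienoate is likely at the temperature a beta-alkyl ynoate needs. A2 is moisture-sensitive and could instead add in Michael or Mukaiyama fashion to chromone C2.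
- Step economy: ring B must be built by a separate sequence before the key step, so the count should be no lower than that of the chosen plan.
- Mechanism: the cycloaddition is of an established type, where the chosen ring switch is not; but it rests on a less stable substrate.

**Alternative 2:** Ring B is cut at C3–C4 and O1–C2.

- Forward key step: 2-heptyl-6-hydroxy-4-methoxybenzaldehyde A4 and the sulfoxonium ylide methyl 2-[3-(dimethyl-oxo-λ6-sulfanylidene)-2-oxopropyl]-4,6-dimethoxybenzoate A5 would be joined with [Cp*RhCl2]2 and AgSbF6. The phenol-directed trivalent rhodium would cleave the formyl C–H bond, the acyl group would migrate to the carbene carbon of A5 (forming C4–C3), and condensation of the phenol on the ketone (forming O1–C2) would give methyl 2-[(5-heptyl-7-methoxy-4-oxo-4H-chromen-2-yl)methyl]-4,6-dimethoxybenzoate A6.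
- Better than the chosen plan on precedent and step count: it closes the same ring from a free salicylaldehyde, with no acetal, no propargylation and no carbinol redox, and the reaction class is established for salicylaldehydes.
- Against: the formyl group of A4 is flanked by the heptyl chain, which crowds the rhodacycle and invites decarbonylation. A5 carries an acidic methylene next to an ortho ester.
- Worse than the chosen plan at the end: A6 is a methyl ester with three methyl ethers, so reaching 21 would need hydrolysis of a doubly ortho-substituted benzoate and a strong Lewis acid, both beside the labile β-resorcylic acid. The chosen plan releases the acid in the ring-forming step and ends with a neutral hydrogenolysis.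
- With benzyl ethers and a benzyl ester this alternative would become a serious competitor.

**Alternative 3:** The C1'–methylene and C2'–carboxyl bonds are cut, so ring C enters as an aryne.

- Forward key step: fluoride would release 3,5-bis(benzyloxy)benzyne A8 from 3,5-bis(benzyloxy)-2-(trimethylsilyl)phenyl trifluoromethanesulfonate A7. The enolate of benzyl 2-[7-(benzyloxy)-5-heptyl-4-oxo-4H-chromen-2-yl]acetate A9 would add to the aryne carbon remote from the neighbouring benzyloxy group, the aryl anion would attack the ester carbonyl, and fragmentation of the four-membered alkoxide would give benzyl 2,4-bis(benzyloxy)-6-{[7-(benzyloxy)-5-heptyl-4-oxo-4H-chromen-2-yl]methyl}benzoate A10.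
- In favour: it is the most convergent of the four plans, and the known regiochemistry of addition to 3-alkoxyarynes puts the carboxyl where it belongs.
- Equal to or better than the chosen plan at the end: one hydrogenolysis of A10 would remove ethers and ester together.
- Against: formal insertion into a C–C bond is established where the aryl anion attacks a ketone or a malonate ester. Here the acceptor is a single benzyl ester and the carbanion is a vinylogous chromone enolate, so plain C-arylation by proton transfer, O-arylation, double arylation and attack at the chromone carbonyl could all compete.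
- Step economy: A7 needs several steps and A9 needs its own chromone synthesis, so the count should be similar to that of the chosen plan.
- Mechanism: the selectivity risk is higher than in the chosen plan, where the nucleophile and the electrophile are held in one molecule.

Key step: step 13

Assumption: 5-iodobenzene-1,3-diol (9) is taken to be purchasable, as its dimethyl ether is; the carbinol centre carried from 7 to 16 is racemic and needs no control because step 12 removes it.

## Route

Step 1
Reactants: 1 5-heptylbenzene-1,3-diol
Product: 3 2-heptyl-4,6-dihydroxybenzaldehyde, via iminium chloride 2 (not isolated)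
Conditions: POCl3, DMF, 0 °C → rt; then H2O, 50 °C
Reagents that add atoms: N,N-dimethylformamide CN(C)C=O; water O
Why: Vilsmeier–Haack formylation; the chloroiminium ion should attack the position para to one hydroxyl and ortho to the other, beside the chain, and not the doubly flanked position between the hydroxyls, as is usual for 5-alkylresorcinols. Hydrolysis of 2 releases the aldehyde.

Step 2
Reactants: 3 2-heptyl-4,6-dihydroxybenzaldehyde
Product: 4 4-(benzyloxy)-2-heptyl-6-hydroxybenzaldehyde
Conditions: BnBr (1.05 equiv), K2CO3 (1.1 equiv), acetone, rt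
Reagents that add atoms: benzyl bromide BrCc1ccccc1
Why: Williamson etherification; the ortho hydroxyl is held in a hydrogen bond to the formyl oxygen and is the weaker nucleophile, so one equivalent of halide with a mild base should alkylate the para hydroxyl alone.

Step 3
Reactants: 4 4-(benzyloxy)-2-heptyl-6-hydroxybenzaldehyde
Product: 5 4-(benzyloxy)-2-heptyl-6-(methoxymethoxy)benzaldehyde
Conditions: NaH, DMF, 0 °C; then MOMCl, 0 °C → rt
Reagents that add atoms: chloromethyl methyl ether COCCl
Why: O-alkylation of the sodium phenoxide (acetal protection); deprotonation breaks the hydrogen bond. The acetal should withstand the organometallic, basic, fluoride and oxidative steps that follow and is the one group meant to leave in acid at step 13.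

Step 4
Reactants: 5 4-(benzyloxy)-2-heptyl-6-(methoxymethoxy)benzaldehyde; 6 3-bromoprop-1-yne (propargyl bromide)
Product: 7 rac-1-[4-(benzyloxy)-2-heptyl-6-(methoxymethoxy)phenyl]but-3-yn-1-ol
Conditions: Zn dust, THF, 0 °C → rt; then sat. aq. NH4Cl
Reagents that add atoms: none
Why: Barbier propargylation; the allenylzinc bromide formed on the metal should add through a cyclic SE2' transition state, which gives the homopropargylic and not the allenic alcohol. The carbinol centre forms as a racemate and is erased at step 12.

Step 5
Reactants: 7 rac-1-[4-(benzyloxy)-2-heptyl-6-(methoxymethoxy)phenyl]but-3-yn-1-ol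
Product: 8 rac-tert-butyl({1-[4-(benzyloxy)-2-heptyl-6-(methoxymethoxy)phenyl]but-3-yn-1-yl}oxy)dimethylsilane
Conditions: TBSCl, imidazole, DMF, rt → 40 °C
Reagents that add atoms: tert-butyl(chloro)dimethylsilane CC(C)(C)[Si](C)(C)Cl
Why: Imidazole-promoted silylation of the secondary alcohol; the silyl ether keeps the hydroxyl from adding to the alkyne in step 10 and should be stable through steps 8 to 10.

Step 6
Reactants: 9 5-iodobenzene-1,3-diol
Product: 10 1,3-bis(benzyloxy)-5-iodobenzene
Conditions: BnBr (2.2 equiv), K2CO3, DMF, 60 °C
Reagents that add atoms: benzyl bromide BrCc1ccccc1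
Why: Double Williamson etherification of an unhindered resorcinol; benzyl ethers are chosen so that ring C can be unmasked by hydrogenolysis at the end.

Step 7
Reactants: 10 1,3-bis(benzyloxy)-5-iodobenzene
Product: 12 2,4-bis(benzyloxy)-6-iodobenzaldehyde, via iminium chloride 11 (not isolated)
Conditions: POCl3, DMF, 0 → 80 °C; then H2O
Reagents that add atoms: N,N-dimethylformamide CN(C)C=O; water O
Why: Vilsmeier–Haack formylation; attack should occur at one of the two equivalent positions para to one benzyloxy group and ortho to the other, next to iodine, and not at the more shielded position between the two benzyloxy groups. The aryl iodide is inert to the reagent.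

Step 8
Reactants: 8 rac-tert-butyl({1-[4-(benzyloxy)-2-heptyl-6-(methoxymethoxy)phenyl]but-3-yn-1-yl}oxy)dimethylsilane; 12 2,4-bis(benzyloxy)-6-iodobenzaldehyde
Product: 13 rac-2,4-bis(benzyloxy)-6-{4-[4-(benzyloxy)-2-heptyl-6-(methoxymethoxy)phenyl]-4-[(tert-butyldimethylsilyl)oxy]but-1-yn-1-yl}benzaldehyde
Conditions: Pd(PPh3)2Cl2 (3 mol%), CuI (5 mol%), Et3N, THF, degassed, rt → 40 °C
Reagents that add atoms: none
Why: Sonogashira coupling; oxidative addition of zerovalent palladium into the C–I bond ortho to the formyl group should be fast near room temperature. Silyl ether, acetal, benzyl ethers and aldehyde are inert to these conditions.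

Step 9
Reactants: 13 rac-2,4-bis(benzyloxy)-6-{4-[4-(benzyloxy)-2-heptyl-6-(methoxymethoxy)phenyl]-4-[(tert-butyldimethylsilyl)oxy]but-1-yn-1-yl}benzaldehyde
Product: 14 rac-2,4-bis(benzyloxy)-6-{4-[4-(benzyloxy)-2-heptyl-6-(methoxymethoxy)phenyl]-4-[(tert-butyldimethylsilyl)oxy]but-1-yn-1-yl}benzoic acid
Conditions: NaClO2, NaH2PO4, 2-methyl-2-butene, t-BuOH/THF/H2O, 0 °C → rt
Reagents that add atoms: sodium chlorite [Na+].[O-]Cl=O
Why: Pinnick oxidation; chlorous acid at about pH 4 should convert the hindered aldehyde to the acid without touching alkyne, acetal or silyl ether. The alkene scavenger removes HOCl before it can chlorinate the alkoxy arenes, and no hindered ester has to be hydrolysed.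

Step 10
Reactants: 14 rac-2,4-bis(benzyloxy)-6-{4-[4-(benzyloxy)-2-heptyl-6-(methoxymethoxy)phenyl]-4-[(tert-butyldimethylsilyl)oxy]but-1-yn-1-yl}benzoic acid
Product: 15 rac-6,8-bis(benzyloxy)-3-{2-[4-(benzyloxy)-2-heptyl-6-(methoxymethoxy)phenyl]-2-[(tert-butyldimethylsilyl)oxy]ethyl}-1H-isochromen-1-one
Conditions: Ph3PAuNTf2 (2 mol%), CH2Cl2, rt
Reagents that add atoms: none
Why: Gold-catalysed cycloisomerisation; pi-activation by the cationic monovalent gold complex should direct the carboxyl oxygen to the alkyl-substituted distal alkyne carbon (6-endo-dig), the mode known for ortho-(alk-1-ynyl)benzoic acids and esters. Protodeauration then gives the enol lactone, and the near-neutral medium spares acetal and silyl ether.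

Step 11
Reactants: 15 rac-6,8-bis(benzyloxy)-3-{2-[4-(benzyloxy)-2-heptyl-6-(methoxymethoxy)phenyl]-2-[(tert-butyldimethylsilyl)oxy]ethyl}-1H-isochromen-1-one
Product: 16 rac-6,8-bis(benzyloxy)-3-{2-[4-(benzyloxy)-2-heptyl-6-(methoxymethoxy)phenyl]-2-hydroxyethyl}-1H-isochromen-1-one
Conditions: TBAF, AcOH (1:1), THF, 0 °C → rt
Reagents that add atoms: none
Why: Fluoride-mediated desilylation; acetic acid buffers the basicity of the fluoride source and of the alkoxide that is set free, so the enol lactone should not be opened.

Step 12
Reactants: 16 rac-6,8-bis(benzyloxy)-3-{2-[4-(benzyloxy)-2-heptyl-6-(methoxymethoxy)phenyl]-2-hydroxyethyl}-1H-isochromen-1-one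
Product: 17 6,8-bis(benzyloxy)-3-{2-[4-(benzyloxy)-2-heptyl-6-(methoxymethoxy)phenyl]-2-oxoethyl}-1H-isochromen-1-one
Conditions: Dess–Martin periodinane, NaHCO3, CH2Cl2, 0 °C → rt
Reagents that add atoms: none
Why: Dess–Martin oxidation; the buffered neutral medium should convert the hindered benzylic carbinol to the aryl ketone without acid that would start step 13 early, and it removes the only stereocentre. Migration of the C3=C4 bond into conjugation with the new ketone would give a tautomer that enters step 13 equally well.

Step 13
Reactants: 17 6,8-bis(benzyloxy)-3-{2-[4-(benzyloxy)-2-heptyl-6-(methoxymethoxy)phenyl]-2-oxoethyl}-1H-isochromen-1-one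
Product: 20 2,4-bis(benzyloxy)-6-{[7-(benzyloxy)-5-heptyl-4-oxo-4H-chromen-2-yl]methyl}benzoic acid, via free phenol 18 (not isolated), via spiro ketal 19 (not isolated)
Conditions: CF3CO2H/CH2Cl2 (1:4), anhydrous, 0 °C → rt; then H2O
Reagents that add atoms: none
Why: Proposed new method: the acid should ionise the aryl methoxymethyl acetal to give phenol 18; protonation of the enol lactone at C4 (or acid-catalysed shift of the double bond into conjugation with the ketone) then makes C3 an acyloxy-stabilised cation, which the ortho phenol captures in a 6-exo-trig closure (the C3=O2 bond lies outside the new ring) to give spiro ketal 19. Ionisation of the acyloxy group, with the carboxyl as leaving group, and loss of a proton from the ketone-flanked CH2 then give the chromone and the free acid. The closest known reactions are the acid cyclodehydration of ortho-hydroxyaryl 1,3-diketones that ends a Baker–Venkataraman chromone synthesis (17 is the enol ester of such a diketone) and the recyclisation of isocoumarins by nitrogen nucleophiles at C3 to isoquinolones. No stereocentre is formed, since the spiro centre of 19 is transient. The step needs attack of the phenol at C3 and not of an outside nucleophile at the lactone carbonyl; the aprotic medium and the weakly nucleophilic acid leave the phenol as the only competent nucleophile, and its position allows only the six-membered closure. Traces of water are harmless, because hydrolysis of the enol lactone would give a diketo acid that cyclises to the same product. The acetal must cleave before the aryl benzyl ethers do, which its far higher acid lability at low temperature should secure. The driving force is the greater stability of the chromone vinylogous ester over the enol lactone.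

Step 14
Reactants: 20 2,4-bis(benzyloxy)-6-{[7-(benzyloxy)-5-heptyl-4-oxo-4H-chromen-2-yl]methyl}benzoic acid
Product: 21 siphulin
Conditions: H2 (1 atm), 10% Pd/C, EtOAc/MeOH, rt
Reagents that add atoms: none
Why: Catalytic hydrogenolysis of three aryl benzyl ethers; the medium is neutral and at room temperature, so the β-resorcylic acid meets neither acid nor heat. Benzyl C–O cleavage on palladium should be much faster than reduction of the chromone C2=C3 bond.

## Compound list

1 | 5-heptylbenzene-1,3-diol (5-heptylresorcinol) | CCCCCCCc1cc(O)cc(O)c1 | starting material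
2 | N-[(2-heptyl-4,6-dihydroxyphenyl)methylidene]-N-methylmethanaminium chloride | CCCCCCCc1cc(O)cc(O)c1C=[N+](C)C.[Cl-] | intermediate
3 | 2-heptyl-4,6-dihydroxybenzaldehyde | CCCCCCCc1cc(O)cc(O)c1C=O | intermediate
4 | 4-(benzyloxy)-2-heptyl-6-hydroxybenzaldehyde | CCCCCCCc1cc(OCc2ccccc2)cc(O)c1C=O | intermediate
5 | 4-(benzyloxy)-2-heptyl-6-(methoxymethoxy)benzaldehyde | CCCCCCCc1cc(OCc2ccccc2)cc(OCOC)c1C=O | intermediate
6 | 3-bromoprop-1-yne (propargyl bromide) | C#CCBr | starting material
7 | rac-1-[4-(benzyloxy)-2-heptyl-6-(methoxymethoxy)phenyl]but-3-yn-1-ol | CCCCCCCc1cc(OCc2ccccc2)cc(OCOC)c1C(O)CC#C | intermediate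
8 | rac-tert-butyl({1-[4-(benzyloxy)-2-heptyl-6-(methoxymethoxy)phenyl]but-3-yn-1-yl}oxy)dimethylsilane | CCCCCCCc1cc(OCc2ccccc2)cc(OCOC)c1C(CC#C)O[Si](C)(C)C(C)(C)C | intermediate
9 | 5-iodobenzene-1,3-diol (5-iodoresorcinol) | Oc1cc(O)cc(I)c1 | starting material
10 | 1,3-bis(benzyloxy)-5-iodobenzene | Ic1cc(OCc2ccccc2)cc(OCc2ccccc2)c1 | intermediate
11 | N-{[2,4-bis(benzyloxy)-6-iodophenyl]methylidene}-N-methylmethanaminium chloride | C[N+](C)=Cc1c(I)cc(OCc2ccccc2)cc1OCc1ccccc1.[Cl-] | intermediate
12 | 2,4-bis(benzyloxy)-6-iodobenzaldehyde | O=Cc1c(I)cc(OCc2ccccc2)cc1OCc1ccccc1 | intermediate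
13 | rac-2,4-bis(benzyloxy)-6-{4-[4-(benzyloxy)-2-heptyl-6-(methoxymethoxy)phenyl]-4-[(tert-butyldimethylsilyl)oxy]but-1-yn-1-yl}benzaldehyde | CCCCCCCc1cc(OCc2ccccc2)cc(OCOC)c1C(CC#Cc1cc(OCc2ccccc2)cc(OCc2ccccc2)c1C=O)O[Si](C)(C)C(C)(C)C | intermediate
14 | rac-2,4-bis(benzyloxy)-6-{4-[4-(benzyloxy)-2-heptyl-6-(methoxymethoxy)phenyl]-4-[(tert-butyldimethylsilyl)oxy]but-1-yn-1-yl}benzoic acid | CCCCCCCc1cc(OCc2ccccc2)cc(OCOC)c1C(CC#Cc1cc(OCc2ccccc2)cc(OCc2ccccc2)c1C(=O)O)O[Si](C)(C)C(C)(C)C | intermediate
15 | rac-6,8-bis(benzyloxy)-3-{2-[4-(benzyloxy)-2-heptyl-6-(methoxymethoxy)phenyl]-2-[(tert-butyldimethylsilyl)oxy]ethyl}-1H-isochromen-1-one | CCCCCCCc1cc(OCc2ccccc2)cc(OCOC)c1C(CC1=Cc2cc(OCc3ccccc3)cc(OCc3ccccc3)c2C(=O)O1)O[Si](C)(C)C(C)(C)C | intermediate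
16 | rac-6,8-bis(benzyloxy)-3-{2-[4-(benzyloxy)-2-heptyl-6-(methoxymethoxy)phenyl]-2-hydroxyethyl}-1H-isochromen-1-one | CCCCCCCc1cc(OCc2ccccc2)cc(OCOC)c1C(O)CC1=Cc2cc(OCc3ccccc3)cc(OCc3ccccc3)c2C(=O)O1 | intermediate
17 | 6,8-bis(benzyloxy)-3-{2-[4-(benzyloxy)-2-heptyl-6-(methoxymethoxy)phenyl]-2-oxoethyl}-1H-isochromen-1-one | CCCCCCCc1cc(OCc2ccccc2)cc(OCOC)c1C(=O)CC1=Cc2cc(OCc3ccccc3)cc(OCc3ccccc3)c2C(=O)O1 | intermediate
18 | 6,8-bis(benzyloxy)-3-{2-[4-(benzyloxy)-2-heptyl-6-hydroxyphenyl]-2-oxoethyl}-1H-isochromen-1-one | CCCCCCCc1cc(OCc2ccccc2)cc(O)c1C(=O)CC1=Cc2cc(OCc3ccccc3)cc(OCc3ccccc3)c2C(=O)O1 | intermediate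
19 | 6',7,8'-tris(benzyloxy)-5-heptylspiro[chromane-2,3'-isochromane]-1',4-dione (racemic at the spiro carbon) | CCCCCCCc1cc(OCc2ccccc2)cc2OC3(CC(=O)c12)Cc1cc(OCc4ccccc4)cc(OCc4ccccc4)c1C(=O)O3 | intermediate
20 | 2,4-bis(benzyloxy)-6-{[7-(benzyloxy)-5-heptyl-4-oxo-4H-chromen-2-yl]methyl}benzoic acid | CCCCCCCc1cc(OCc2ccccc2)cc2oc(Cc3cc(OCc4ccccc4)cc(OCc4ccccc4)c3C(=O)O)cc(=O)c12 | intermediate
21 | siphulin, 2-[(5-heptyl-7-hydroxy-4-oxo-4H-chromen-2-yl)methyl]-4,6-dihydroxybenzoic acid | CCCCCCCc1cc(O)cc2oc(Cc3cc(O)cc(O)c3C(=O)O)cc(=O)c12 | target

## Step count and least certain steps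

Total: 14 steps. Longest linear sequence: 12 steps (steps 1 to 5 and 8 to 14, from 1); the ring C branch is 2 steps (6 and 7).

**Step 13 (key step, proposed new method).**
- What may go wrong: the sequence may stall at, or revert from, the spiro ketal stage if ionisation of the acyloxy group is slow. The methoxymethyl cation may alkylate one of the alkoxy arenes. Prolonged acid may begin to cleave benzyl ethers or protonate the electron-rich acid at the carboxyl-bearing carbon, with loss of CO2. The remedy within the step is a short reaction time at low temperature.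
- Fallback by known chemistry: from 17, cold aqueous LiOH in THF would saponify the enol ester, and careful acidification would give the diketo acid 2,4-bis(benzyloxy)-6-{4-[4-(benzyloxy)-2-heptyl-6-(methoxymethoxy)phenyl]-2,4-dioxobutyl}benzoic acid F1. Brief treatment of F1 with aqueous HCl in THF would then remove the acetal and effect the classical cyclodehydration of an ortho-hydroxyaryl 1,3-diketone, which comes back to the route at 20.

**Step 10.**
- What may go wrong: competing 5-exo-dig closure to an alkylidene phthalide, or loss of the acetal or silyl ether through adventitious strong acid from the catalyst.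
- Fallback: from 14, methylation (MeI, K2CO3, DMF) would give methyl 2,4-bis(benzyloxy)-6-{4-[4-(benzyloxy)-2-heptyl-6-(methoxymethoxy)phenyl]-4-[(tert-butyldimethylsilyl)oxy]but-1-yn-1-yl}benzoate F2. Electrophilic iodocyclisation of F2 (I2, NaHCO3, CH2Cl2), which is reliably 6-endo for ortho-alkynylbenzoates, would give 6,8-bis(benzyloxy)-3-{2-[4-(benzyloxy)-2-heptyl-6-(methoxymethoxy)phenyl]-2-[(tert-butyldimethylsilyl)oxy]ethyl}-4-iodo-1H-isochromen-1-one F3. Palladium-catalysed reduction of the vinyl iodide (Pd(PPh3)4, Bu3SnH, THF) would return to the route at 15.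

**Step 11.**
- What may go wrong: opening of the enol lactone by the basic fluoride source, or slow cleavage at the hindered carbinol that forces harsher conditions.
- Fallback: the order is changed so that fluoride never meets the lactone. From 14, TBAF with AcOH would give the hydroxy acid 2,4-bis(benzyloxy)-6-{4-[4-(benzyloxy)-2-heptyl-6-(methoxymethoxy)phenyl]-4-hydroxybut-1-yn-1-yl}benzoic acid F4. Cyclisation of F4 with Ph3PAuNTf2 would rejoin the route at 16; the carboxyl, held ortho to the alkyne, should outrun the 5-endo closure of the free hydroxyl.

**Step 4.**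
- What may go wrong: formation of the allenyl carbinol alongside the homopropargylic one, or slow addition to the hindered, electron-rich aldehyde with Wurtz-type coupling of the halide.
- Fallback: from 5, propargylation with allenylboronic acid pinacol ester would transfer the three-carbon unit through a closed six-membered transition state with allenyl-to-propargyl transposition, and aqueous work-up would return directly to 7. No new compound is made.

**Step 14.**
- What may go wrong: over-reduction of the chromone C2=C3 bond, or slow cleavage through catalyst poisoning.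
- Fallback: from 20, non-reductive debenzylation with BCl3 and pentamethylbenzene as cation trap in CH2Cl2 at −78 °C, with a cold quench, would give 21 directly. No new compound is made.

## Further compounds

F1 | step 13 | 2,4-bis(benzyloxy)-6-{4-[4-(benzyloxy)-2-heptyl-6-(methoxymethoxy)phenyl]-2,4-dioxobutyl}benzoic acid | CCCCCCCc1cc(OCc2ccccc2)cc(OCOC)c1C(=O)CC(=O)Cc1cc(OCc2ccccc2)cc(OCc2ccccc2)c1C(=O)O
F2 | step 10 | rac-methyl 2,4-bis(benzyloxy)-6-{4-[4-(benzyloxy)-2-heptyl-6-(methoxymethoxy)phenyl]-4-[(tert-butyldimethylsilyl)oxy]but-1-yn-1-yl}benzoate | CCCCCCCc1cc(OCc2ccccc2)cc(OCOC)c1C(CC#Cc1cc(OCc2ccccc2)cc(OCc2ccccc2)c1C(=O)OC)O[Si](C)(C)C(C)(C)C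
F3 | step 10 | rac-6,8-bis(benzyloxy)-3-{2-[4-(benzyloxy)-2-heptyl-6-(methoxymethoxy)phenyl]-2-[(tert-butyldimethylsilyl)oxy]ethyl}-4-iodo-1H-isochromen-1-one | CCCCCCCc1cc(OCc2ccccc2)cc(OCOC)c1C(CC1=C(I)c2cc(OCc3ccccc3)cc(OCc3ccccc3)c2C(=O)O1)O[Si](C)(C)C(C)(C)C
F4 | step 11 | rac-2,4-bis(benzyloxy)-6-{4-[4-(benzyloxy)-2-heptyl-6-(methoxymethoxy)phenyl]-4-hydroxybut-1-yn-1-yl}benzoic acid | CCCCCCCc1cc(OCc2ccccc2)cc(OCOC)c1C(O)CC#Cc1cc(OCc2ccccc2)cc(OCc2ccccc2)c1C(=O)O
F0 | step 4 | none | none
F0 | step 14 | none | none
A1 | alternative 1 | benzyl 4-[7-(benzyloxy)-5-heptyl-4-oxo-4H-chromen-2-yl]but-2-ynoate | CCCCCCCc1cc(OCc2ccccc2)cc2oc(CC#CC(=O)OCc3ccccc3)cc(=O)c12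
A2 | alternative 1 | 1-methoxy-1,3-bis(trimethylsilyloxy)buta-1,3-diene | COC(O[Si](C)(C)C)=CC(=C)O[Si](C)(C)C
A3 | alternative 1 | benzyl 2-{[7-(benzyloxy)-5-heptyl-4-oxo-4H-chromen-2-yl]methyl}-4,6-dihydroxybenzoate | CCCCCCCc1cc(OCc2ccccc2)cc2oc(Cc3cc(O)cc(O)c3C(=O)OCc3ccccc3)cc(=O)c12
A4 | alternative 2 | 2-heptyl-6-hydroxy-4-methoxybenzaldehyde | CCCCCCCc1cc(OC)cc(O)c1C=O
A5 | alternative 2 | methyl 2-[3-(dimethyl-oxo-λ6-sulfanylidene)-2-oxopropyl]-4,6-dimethoxybenzoate | COC(=O)c1c(CC(=O)C=S(C)(C)=O)cc(OC)cc1OC
A6 | alternative 2 | methyl 2-[(5-heptyl-7-methoxy-4-oxo-4H-chromen-2-yl)methyl]-4,6-dimethoxybenzoate | CCCCCCCc1cc(OC)cc2oc(Cc3cc(OC)cc(OC)c3C(=O)OC)cc(=O)c12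
A7 | alternative 3 | 3,5-bis(benzyloxy)-2-(trimethylsilyl)phenyl trifluoromethanesulfonate | C[Si](C)(C)c1c(OS(=O)(=O)C(F)(F)F)cc(OCc2ccccc2)cc1OCc1ccccc1
A8 | alternative 3 | 3,5-bis(benzyloxy)benzyne | C1#CC(OCc2ccccc2)=CC(OCc2ccccc2)=C1
A9 | alternative 3 | benzyl 2-[7-(benzyloxy)-5-heptyl-4-oxo-4H-chromen-2-yl]acetate | CCCCCCCc1cc(OCc2ccccc2)cc2oc(CC(=O)OCc3ccccc3)cc(=O)c12
A10 | alternative 3 | benzyl 2,4-bis(benzyloxy)-6-{[7-(benzyloxy)-5-heptyl-4-oxo-4H-chromen-2-yl]methyl}benzoate | CCCCCCCc1cc(OCc2ccccc2)cc2oc(Cc3cc(OCc4ccccc4)cc(OCc4ccccc4)c3C(=O)OCc3ccccc3)cc(=O)c12
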